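**The flask.** Start from a small charge: 0.2 mol% of free catalyst, with partner, carries starting material to target in a closed, stirred flask.

the same everywhere: starting material 0.020 M; free catalyst 0.2 mol%

| run | partner | second substrate | remark | time |
|---|---|---|---|---|
| alder | 1.3 equiv | 0.20 equiv | run made earlier |  |
| cedar | 5.3 equiv | 0.20 equiv | run made earlier |  |
| Saturday's | 7.20 equiv | 0.200 equiv |  | 50 min |
| Friday's | 1.80 equiv | 0.200 equiv |  | 12 min |

| run | time / min | target / % | starting material / % |
|---|---|---|---|
| alder | 1.00 | 2.0 | 94.8 |
| alder | 1.50 | 4.9 | 95.6 |
| alder | 2.50 | 7.4 | 92.4 |
| alder | 4.00 | 9.7 | 87.7 |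
| alder | 8.00 | 14.0 | 80.1 |
| alder | 12.0 | 17.7 | 78.0 |
| cedar | 0.833 | 13.2 | 85.1 |
| cedar | 2.50 | 26.6 | 68.6 |
| cedar | 4.00 | 34.9 | 58.7 |
| cedar | 6.00 | 42.0 | 50.1 |
| cedar | 10.0 | 48.0 | 39.6 |
| cedar | 12.0 | 50.7 | 36.7 |

(each reading ± 1 percentage point)



- which one finishes higher in amount of target, in percent of the starting material charged ("neither" within 2 percentage points) (Saturday's / Friday's / neither)
- amount of target at the end, in percent of the starting material charged, Saturday's
- amount of target at the end, in percent of the starting material charged, Friday's

**One molecule.** Follow a molecule of starting material once it is consumed and ask its chance of standing as target. Cedar's last reading gives 0.801: call this target over starting material lost the target share, a selectivity. Alder's last reading gives 0.805.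

**Bench rule.** Count elapsed time constants as the log of charge over what is left. Cedar's readings reach 1.00 by 12.0 min, and that count stands 4.03 times above alder's for 4.08 times the partner, so scale it with partner, the other charges held. For Friday's, on cedar's clock, the rule gives a loss of 28.9% of its starting material and an estimate of 23.1% target. For Saturday's, at that same time, it gives a loss of 74.4% and an estimate of 59.6% target.

**The border.** Saturday's runs 4.17 times as long as cedar's last reading, so the rule is stretched past what was read. Cedar's share also slips: between 6.00 min and 12.0 min each molecule lost gave 0.649 target, a scattered reading, but less than the share. Let Saturday's estimated remainder react at that chance and the reckoning reaches 76.2%. My reckoning therefore puts Saturday's between 59.6% and 76.2%, far above Friday's.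

**The forecast.** It names Saturday's, with 66% and 23%, and reads the slowing thus: “the catalyst is dying rather than the reagents running out”. Its Saturday's figure lies inside my bracket.

**The result.** Saturday's finishes higher, 64.5% against 21.2%.

    starting material + partner + free catalyst → free catalyst + target (k = 46300 M⁻² min⁻¹)
    starting material + target → side product (k = 1.70 M⁻¹ min⁻¹)
    2 free catalyst → spent catalyst (k = 3850 M⁻¹ min⁻¹)
    second substrate + partner + free catalyst → free catalyst + second product (k = 16000 M⁻² min⁻¹)

Saturday's consumes 96.0% of its starting material, so its target share ends at 0.672, below the reading from cedar. On Saturday's, target is made 10.3 times faster than it is used at 2.78 min, but at 50.0 min making runs at 0.649 of using. So Saturday's has passed its top: target stands at 64.8% after 25.0 min and 64.5% at the end.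

**Next flask.** Raise Saturday's starting material to 0.034 M, holding equivalents. With 0.14% of that flask's starting material left, the target share read from cedar gives 80.0%. The flask gives 80.9%.

The earlier runs and the new flask stem from a simulated flask with made-up constants, noise included.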